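**Assumption:** the target SMILES has no stereocentre and no stereogenic double bond, so the compound is achiral and needs no enantiocontrol. The one stereocentre that appears on the way (C3 of 9) is made racemic and removed in step 5.

**Retrosynthetic overview**
- Target 12 ⇐ one global hydrogenation (C≡C, C=C, two O‑benzyl groups) of enynone 11.
- 11 ⇐ dehydration of β‑hydroxy ketone 9 ⇐ directed aldol (C2–C3 bond) between the lithium enolate of acetophenone 2 and ynal 6; this is the fragment union.
- 6 ⇐ oxidation of alkynol 5 ⇐ Sonogashira coupling of aryl iodide 3 with hept‑6‑yn‑1‑ol 4; 2 ⇐ O‑benzylation of 1.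
- No ring is formed: both benzene rings are bought intact.

**Route**

Step 1
Reactants: 1 2'-hydroxy-6'-methoxyacetophenone
Product: 2 1-[2-(benzyloxy)-6-methoxyphenyl]ethan-1-one
Conditions: BnBr (1.2 equiv), K2CO3 (2 equiv), DMF, 60 °C
Reagents that add atoms: benzyl bromide, BrCc1ccccc1
Why: Williamson ether synthesis, in which the phenoxide formed in warm DMF is benzylated by SN2 and the acidic OH is thereby masked before the LDA step.

Step 2
Reactants: 3 1-(benzyloxy)-4-iodobenzene; 4 hept-6-yn-1-ol (1.2 equiv)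
Product: 5 7-[4-(benzyloxy)phenyl]hept-6-yn-1-ol
Conditions: PdCl2(PPh3)2 (2 mol %), CuI (4 mol %), Et3N/THF, degassed, rt
Reagents that add atoms: none
Why: Sonogashira coupling of an aryl iodide with a terminal alkyne runs at room temperature and tolerates the free primary alcohol and the benzyl ether.

Step 3
Reactants: 5 7-[4-(benzyloxy)phenyl]hept-6-yn-1-ol
Product: 6 7-[4-(benzyloxy)phenyl]hept-6-ynal
Conditions: Dess–Martin periodinane (1.2 equiv), CH2Cl2, 0 °C to rt
Reagents that add atoms: none
Why: Dess–Martin oxidation stops at the aldehyde under near-neutral conditions that leave the internal alkyne and the benzyl ether untouched.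

Step 4
Reactants: 2 1-[2-(benzyloxy)-6-methoxyphenyl]ethan-1-one; 6 7-[4-(benzyloxy)phenyl]hept-6-ynal
Product: 9 rac-1-[2-(benzyloxy)-6-methoxyphenyl]-9-[4-(benzyloxy)phenyl]-3-hydroxynon-8-yn-1-one, via lithium enolate 7 (not isolated), via lithium aldolate 8 (not isolated)
Conditions: LDA (1.1 equiv), THF, −78 °C; then 6, −78 °C; sat. aq. NH4Cl at −78 °C
Reagents that add atoms: none
Why: Directed crossed aldol addition, in which the methyl ketone (one enolisable site) is fully converted to its lithium enolate before the enolisable aldehyde is added cold, so cross-addition beats aldehyde self-condensation; the new C3 carbinol centre is racemic and is erased in step 5.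

Step 5
Reactants: 9 rac-1-[2-(benzyloxy)-6-methoxyphenyl]-9-[4-(benzyloxy)phenyl]-3-hydroxynon-8-yn-1-one
Product: 11 (E)-1-[2-(benzyloxy)-6-methoxyphenyl]-9-[4-(benzyloxy)phenyl]non-2-en-8-yn-1-one, via β-mesylate 10 (not isolated)
Conditions: MsCl, Et3N, CH2Cl2, 0 °C; then DBU, rt
Reagents that add atoms: none
Why: Mesylation followed by E1cB elimination of the β-mesyloxy ketone gives the conjugated, thermodynamically preferred E-enone, with the alkyne and the ethers inert.

Step 6
Reactants: 11 (E)-1-[2-(benzyloxy)-6-methoxyphenyl]-9-[4-(benzyloxy)phenyl]non-2-en-8-yn-1-one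
Product: 12 1-(2-hydroxy-6-methoxyphenyl)-9-(4-hydroxyphenyl)nonan-1-one
Conditions: H2 (1 atm), 10 % Pd/C, EtOAc/EtOH, rt
Reagents that add atoms: none
Why: Catalytic hydrogenation and hydrogenolysis over Pd/C saturates the alkyne and the enone C=C (fast, before the ortho-phenol is freed) and cleaves both benzyl ethers, while the di-ortho-substituted aryl ketone and the aryl methyl ether survive at 1 atm; no stereocentre remains.

**Compound list**
1 | 2'-hydroxy-6'-methoxyacetophenone | COc1cccc(O)c1C(C)=O | starting material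
2 | 1-[2-(benzyloxy)-6-methoxyphenyl]ethan-1-one | COc1cccc(OCc2ccccc2)c1C(C)=O | intermediate
3 | 1-(benzyloxy)-4-iodobenzene | Ic1ccc(OCc2ccccc2)cc1 | starting material
4 | hept-6-yn-1-ol | C#CCCCCCO | starting material
5 | 7-[4-(benzyloxy)phenyl]hept-6-yn-1-ol | OCCCCCC#Cc1ccc(OCc2ccccc2)cc1 | intermediate
6 | 7-[4-(benzyloxy)phenyl]hept-6-ynal | O=CCCCCC#Cc1ccc(OCc2ccccc2)cc1 | intermediate
7 | lithium 1-[2-(benzyloxy)-6-methoxyphenyl]ethen-1-olate (lithium enolate of 2) | C=C(O[Li])c1c(OC)cccc1OCc1ccccc1 | intermediate (not isolated)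
8 | lithium aldolate of 9 (racemic) | COc1cccc(OCc2ccccc2)c1C(=O)CC(O[Li])CCCCC#Cc1ccc(OCc2ccccc2)cc1 | intermediate (not isolated)
9 | rac-1-[2-(benzyloxy)-6-methoxyphenyl]-9-[4-(benzyloxy)phenyl]-3-hydroxynon-8-yn-1-one | COc1cccc(OCc2ccccc2)c1C(=O)CC(O)CCCCC#Cc1ccc(OCc2ccccc2)cc1 | intermediate
10 | rac-1-[2-(benzyloxy)-6-methoxyphenyl]-9-[4-(benzyloxy)phenyl]-1-oxonon-8-yn-3-yl methanesulfonate | COc1cccc(OCc2ccccc2)c1C(=O)CC(OS(C)(=O)=O)CCCCC#Cc1ccc(OCc2ccccc2)cc1 | intermediate (not isolated)
11 | (E)-1-[2-(benzyloxy)-6-methoxyphenyl]-9-[4-(benzyloxy)phenyl]non-2-en-8-yn-1-one | COc1cccc(OCc2ccccc2)c1C(=O)/C=C/CCCCC#Cc1ccc(OCc2ccccc2)cc1 | intermediate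
12 | 1-(2-hydroxy-6-methoxyphenyl)-9-(4-hydroxyphenyl)nonan-1-one (achiral) | COc1cccc(O)c1C(=O)CCCCCCCCc1ccc(O)cc1 | target

**Totals**
Total step count: 6. Longest linear sequence: 5 steps (3/4 → 5 → 6 → 9 → 11 → 12).

**Three steps most likely to fail, with fallbacks**

Step 4 (aldol addition). The risk is proton transfer to the enolisable aldehyde, self-condensation of 6, or retro-aldol on warming. The fallback sets out from 2 and comes back at 9. Ketone 2 is converted with TMSOTf and Et3N in CH2Cl2 at 0 °C into the silyl enol ether {[1-(2-(benzyloxy)-6-methoxyphenyl)ethenyl]oxy}trimethylsilane F1. This neutral nucleophile adds to 6 in a Lewis-acid-catalysed Mukaiyama aldol (Sc(OTf)3, 5 mol %, CH2Cl2, −78 °C) to give the O-silyl aldol rac-1-[2-(benzyloxy)-6-methoxyphenyl]-9-[4-(benzyloxy)phenyl]-3-[(trimethylsilyl)oxy]non-8-yn-1-one F2. Brief treatment with 1 M HCl in THF at 0 °C removes the silyl group and gives 9, so no basic enolate ever meets the aldehyde.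

Step 6 (global hydrogenation). The risk is over-reduction of the aryl ketone or stalling before both benzyl groups are gone. The fallback sets out from 11 and comes back at 12. Hydrogenation over Pd/C poisoned with diphenyl sulfide (H2 1 atm, EtOAc, rt) saturates only the alkyne and the enone C=C and gives 1-[2-(benzyloxy)-6-methoxyphenyl]-9-[4-(benzyloxy)phenyl]nonan-1-one F3, with ketone and benzyl ethers intact. Both benzyl ethers are then removed non-reductively with BCl3 and pentamethylbenzene as cation scavenger in CH2Cl2 at −78 °C (short reaction time, MeOH quench). The aryl methyl ether is not cleaved at this temperature, and 12 results.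

Step 2 (Sonogashira coupling). The risk is Glaser homocoupling of alkynol 4 or sluggish coupling of the free alkynol. The fallback sets out from 3 and comes back at 5. Iodide 3 is coupled with ethynyltrimethylsilane (PdCl2(PPh3)2, CuI, Et3N) to give {[4-(benzyloxy)phenyl]ethynyl}trimethylsilane F4. K2CO3 in MeOH desilylates it to 1-(benzyloxy)-4-ethynylbenzene F5. n-BuLi in THF at −78 °C gives lithium [4-(benzyloxy)phenyl]acetylide F6, which is alkylated with (5-bromopentyloxy)(tert-butyl)dimethylsilane in THF/DMPU (−78 °C to rt) to give {[7-(4-(benzyloxy)phenyl)hept-6-yn-1-yl]oxy}(tert-butyl)dimethylsilane F7. TBAF in THF then releases 5. The chain is thus attached by C(sp)–C(sp3) alkylation instead of by cross-coupling of the alkynol.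

**Further compounds**
F1 | step 4 | {[1-(2-(benzyloxy)-6-methoxyphenyl)ethenyl]oxy}trimethylsilane | C=C(O[Si](C)(C)C)c1c(OC)cccc1OCc1ccccc1
F2 | step 4 | rac-1-[2-(benzyloxy)-6-methoxyphenyl]-9-[4-(benzyloxy)phenyl]-3-[(trimethylsilyl)oxy]non-8-yn-1-one | COc1cccc(OCc2ccccc2)c1C(=O)CC(O[Si](C)(C)C)CCCCC#Cc1ccc(OCc2ccccc2)cc1
F3 | step 6 | 1-[2-(benzyloxy)-6-methoxyphenyl]-9-[4-(benzyloxy)phenyl]nonan-1-one | COc1cccc(OCc2ccccc2)c1C(=O)CCCCCCCCc1ccc(OCc2ccccc2)cc1
F4 | step 2 | {[4-(benzyloxy)phenyl]ethynyl}trimethylsilane | C[Si](C)(C)C#Cc1ccc(OCc2ccccc2)cc1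
F5 | step 2 | 1-(benzyloxy)-4-ethynylbenzene | C#Cc1ccc(OCc2ccccc2)cc1
F6 | step 2 | lithium [4-(benzyloxy)phenyl]acetylide | [Li]C#Cc1ccc(OCc2ccccc2)cc1
F7 | step 2 | {[7-(4-(benzyloxy)phenyl)hept-6-yn-1-yl]oxy}(tert-butyl)dimethylsilane | CC(C)(C)[Si](C)(C)OCCCCCC#Cc1ccc(OCc2ccccc2)cc1
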